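**Retrosynthetic overview**
- The target is unit A (7-methoxycoumarin) joined through its C8 oxygen to C8' of unit B (5',7'-dihydroxycoumarin). The last operations are debenzylation and oxidation of the C2' methylene of a 2H-chromene to the lactone carbonyl.
- The pyran ring of unit B is opened at C4'–C4a' and O1'–C2' to an aryl propargyl ether. The structural feature used is that in ring B C8' carries the diaryl ether oxygen, so C4a' is the only free carbon ortho to O1' and a propargyl group on O1' can only end up there.
- The propargyl ether comes from a symmetric 2-aryloxy-5-benzyloxyresorcinol by mono-propargylation and benzylation of the second hydroxyl.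
- The resorcinol comes from double Baeyer–Villiger oxidation of a 2-aryloxyisophthalaldehyde. Its diaryl ether bond is made by SNAr of 8-hydroxy-7-methoxycoumarin on 5-(benzyloxy)-2-fluoroisophthalaldehyde.
- Ring order: unit A is bought intact, the benzene ring of unit B comes from 4-fluoro-3,5-dimethylphenol, the pyran ring of unit B is closed in step 9 and becomes the lactone in step 10.

Key step: step 9

Assumption: 8-hydroxy-7-methoxycoumarin is taken as a purchasable coumarin. The benzyl ether is installed only after the methyl groups are oxidized, because its OCH2 group would not survive radical bromination. The second phenol is benzylated before the key step so that no free phenol meets the chromium oxidant.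

**Step 1**
Reactants: 1 4-fluoro-3,5-dimethylphenol
Product: 2 4-fluoro-3,5-dimethylphenyl acetate
Conditions: Ac2O, pyridine, DMAP (cat.), CH2Cl2, rt
Reagents that add atoms: acetic anhydride, CC(=O)OC(C)=O
Why: O-acetylation (nucleophilic acyl substitution) masks the phenol and deactivates the ring, so that the following bromination is confined to the two benzylic methyl groups.

**Step 2**
Reactants: 2 4-fluoro-3,5-dimethylphenyl acetate
Product: 3 3,5-bis(dibromomethyl)-4-fluorophenyl acetate
Conditions: NBS (4.5 equiv), AIBN (cat.), PhCF3, reflux, visible light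
Reagents that add atoms: N-bromosuccinimide, O=C1CCC(=O)N1Br
Why: Wohl–Ziegler radical bromination should take each methyl group to the dibromomethyl stage, the third bromination being slowed by the crowding next to fluorine.

**Step 3**
Reactants: 3 3,5-bis(dibromomethyl)-4-fluorophenyl acetate
Product: 5 2-fluoro-5-hydroxybenzene-1,3-dicarbaldehyde, via 4-fluoro-3,5-diformylphenyl acetate 4 (not isolated)
Conditions: AgNO3, acetone/H2O, reflux; then aq. HCl, 60 °C
Reagents that add atoms: water, O
Why: Silver-assisted hydrolysis of the geminal dibromides gives the two aldehydes and acid hydrolysis removes the aryl acetate; no nucleophilic base is present, so the fluoride between the two formyl groups should stay in place.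

**Step 4**
Reactants: 5 2-fluoro-5-hydroxybenzene-1,3-dicarbaldehyde; 6 benzyl bromide
Product: 7 5-(benzyloxy)-2-fluorobenzene-1,3-dicarbaldehyde
Conditions: BnBr (1.5 equiv), K2CO3, acetone, rt
Reagents that add atoms: benzyl bromide, BrCc1ccccc1
Why: Williamson etherification of the acidic phenol with excess benzyl bromide at room temperature should outrun attack of the weakly nucleophilic phenoxide on the activated fluoride of the product.

**Step 5**
Reactants: 7 5-(benzyloxy)-2-fluorobenzene-1,3-dicarbaldehyde; 8 8-hydroxy-7-methoxycoumarin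
Product: 9 5-(benzyloxy)-2-[(7-methoxy-2-oxo-2H-chromen-8-yl)oxy]benzene-1,3-dicarbaldehyde
Conditions: K2CO3, DMF, 60 °C
Reagents that add atoms: none
Why: Nucleophilic aromatic substitution (addition–elimination) of the fluoride by the coumarin phenoxide, with the Meisenheimer intermediate stabilized by both ortho formyl groups, should build the hindered diaryl ether.

**Step 6**
Reactants: 9 5-(benzyloxy)-2-[(7-methoxy-2-oxo-2H-chromen-8-yl)oxy]benzene-1,3-dicarbaldehyde
Product: 11 8-[4-(benzyloxy)-2,6-dihydroxyphenoxy]-7-methoxy-2H-chromen-2-one, via bis-formate ester 10 (not isolated)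
Conditions: mCPBA (2.5 equiv), CH2Cl2, 0 °C to rt; aq. Na2S2O3/NaHCO3 wash; then Et3N (cat.), MeOH, rt
Reagents that add atoms: 3-chloroperoxybenzoic acid, OOC(=O)c1cccc(Cl)c1
Why: Double Baeyer–Villiger (Dakin-type) oxidation, in which the aryl group migrates because each formyl group sits ortho to the aryloxy donor, gives the bis-formate, and mild methanolysis frees the two phenols without opening the lactone.

**Step 7**
Reactants: 11 8-[4-(benzyloxy)-2,6-dihydroxyphenoxy]-7-methoxy-2H-chromen-2-one; 12 propargyl bromide
Product: 13 8-[4-(benzyloxy)-2-hydroxy-6-(prop-2-yn-1-yloxy)phenoxy]-7-methoxy-2H-chromen-2-one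
Conditions: propargyl bromide (1.0 equiv), K2CO3, acetone, 40 °C
Reagents that add atoms: propargyl bromide, C#CCBr
Why: Williamson mono-alkylation of two equivalent hydroxyls needs no regiocontrol; the mono-ether is separated from bis-ether and unreacted diol, and the diol is recycled.

**Step 8**
Reactants: 13 8-[4-(benzyloxy)-2-hydroxy-6-(prop-2-yn-1-yloxy)phenoxy]-7-methoxy-2H-chromen-2-one; 6 benzyl bromide
Product: 14 8-[2,4-bis(benzyloxy)-6-(prop-2-yn-1-yloxy)phenoxy]-7-methoxy-2H-chromen-2-one
Conditions: BnBr, K2CO3, DMF, rt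
Reagents that add atoms: benzyl bromide, BrCc1ccccc1
Why: Williamson benzylation caps the future 7'-hydroxyl, so that both phenols later fall in one deprotection and no free phenol is exposed to the heating or to the chromium oxidant.

**Step 9**
Reactants: 14 8-[2,4-bis(benzyloxy)-6-(prop-2-yn-1-yloxy)phenoxy]-7-methoxy-2H-chromen-2-one
Product: 18 8-{[5,7-bis(benzyloxy)-2H-chromen-8-yl]oxy}-7-methoxy-2H-chromen-2-one, via allenyl dienone 15 (not isolated), via ortho-allenylphenol 16 (not isolated), via ortho-quinone methide 17 (not isolated)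
Conditions: PhNEt2 (dilute), 210 °C, sealed tube, Ar
Reagents that add atoms: none
Why: A thermal aryl propargyl ether Claisen rearrangement ([3,3]-sigmatropic shift) moves the propargyl group from O1' to C4a' as an allenyl group, forming the C4'–C4a' bond in dienone 15, which enolizes to allenylphenol 16. A 1,5-hydrogen shift from the phenol O–H to the central allene carbon gives the (Z)-ortho-quinone methide 17, and a thermal disrotatory oxa-6π electrocyclization closes the pyran ring of unit B by forming O1'–C2'. The closest known reaction type is the thermal conversion of aryl propargyl ethers, including 3,5-dialkoxyphenyl ones, into 2H-chromenes in N,N-diethylaniline. No stereocentre remains in the product, since the one in 15 is lost on enolization. The step needs site selectivity (C4a', not C8') and ring-size selectivity (chromene, not 2-methylbenzofuran): C8' carries the aryloxy group, so a shift to it gives a dienone that cannot tautomerize and returns by the reverse shift, and the absence of fluoride or strong base keeps the phenol of 16 from adding 5-exo to the allene.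

**Step 10**
Reactants: 18 8-{[5,7-bis(benzyloxy)-2H-chromen-8-yl]oxy}-7-methoxy-2H-chromen-2-one
Product: 19 8-{[5,7-bis(benzyloxy)-2-oxo-2H-chromen-8-yl]oxy}-7-methoxy-2H-chromen-2-one
Conditions: pyridinium chlorochromate C5H5NH[CrO3Cl] (excess), Celite, CH2Cl2, reflux
Reagents that add atoms: pyridinium chlorochromate, [O-][Cr](=O)(=O)Cl.c1cc[nH+]cc1
Why: Allylic oxidation by hexavalent chromium at the C2' methylene, which is both allylic and bound to oxygen, is a known way from 2H-chromenes to coumarins and should leave the aryl benzyl ethers and unit A untouched.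

**Step 11**
Reactants: 19 8-{[5,7-bis(benzyloxy)-2-oxo-2H-chromen-8-yl]oxy}-7-methoxy-2H-chromen-2-one
Product: 20 8-[(5,7-dihydroxy-2-oxo-2H-chromen-8-yl)oxy]-7-methoxy-2H-chromen-2-one (target)
Conditions: BCl3, pentamethylbenzene, CH2Cl2, −78 °C; then MeOH, H2O
Reagents that add atoms: none
Why: Lewis-acid cleavage of the two benzyl ethers with capture of the benzyl cation by pentamethylbenzene (Friedel–Crafts scavenging) should spare the aryl methyl ether, the diaryl ether and both lactones at low temperature.

**Compound list**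
1 | 4-fluoro-3,5-dimethylphenol | Cc1cc(O)cc(C)c1F | starting material
2 | 4-fluoro-3,5-dimethylphenyl acetate | CC(=O)Oc1cc(C)c(F)c(C)c1 | intermediate
3 | 3,5-bis(dibromomethyl)-4-fluorophenyl acetate | CC(=O)Oc1cc(C(Br)Br)c(F)c(C(Br)Br)c1 | intermediate
4 | 4-fluoro-3,5-diformylphenyl acetate (formed in the flask in step 3) | CC(=O)Oc1cc(C=O)c(F)c(C=O)c1 | intermediate
5 | 2-fluoro-5-hydroxybenzene-1,3-dicarbaldehyde | O=Cc1cc(O)cc(C=O)c1F | intermediate
6 | benzyl bromide | BrCc1ccccc1 | starting material
7 | 5-(benzyloxy)-2-fluorobenzene-1,3-dicarbaldehyde | O=Cc1cc(OCc2ccccc2)cc(C=O)c1F | intermediate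
8 | 8-hydroxy-7-methoxycoumarin (8-hydroxy-7-methoxy-2H-chromen-2-one) | COc1ccc2ccc(=O)oc2c1O | starting material
9 | 5-(benzyloxy)-2-[(7-methoxy-2-oxo-2H-chromen-8-yl)oxy]benzene-1,3-dicarbaldehyde | COc1ccc2ccc(=O)oc2c1Oc1c(C=O)cc(OCc2ccccc2)cc1C=O | intermediate
10 | 5-(benzyloxy)-2-[(7-methoxy-2-oxo-2H-chromen-8-yl)oxy]-1,3-phenylene diformate (formed in the flask in step 6) | COc1ccc2ccc(=O)oc2c1Oc1c(OC=O)cc(OCc2ccccc2)cc1OC=O | intermediate
11 | 8-[4-(benzyloxy)-2,6-dihydroxyphenoxy]-7-methoxy-2H-chromen-2-one | COc1ccc2ccc(=O)oc2c1Oc1c(O)cc(OCc2ccccc2)cc1O | intermediate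
12 | propargyl bromide (3-bromoprop-1-yne) | C#CCBr | starting material
13 | 8-[4-(benzyloxy)-2-hydroxy-6-(prop-2-yn-1-yloxy)phenoxy]-7-methoxy-2H-chromen-2-one | COc1ccc2ccc(=O)oc2c1Oc1c(O)cc(OCc2ccccc2)cc1OCC#C | intermediate
14 | 8-[2,4-bis(benzyloxy)-6-(prop-2-yn-1-yloxy)phenoxy]-7-methoxy-2H-chromen-2-one | COc1ccc2ccc(=O)oc2c1Oc1c(OCc2ccccc2)cc(OCc2ccccc2)cc1OCC#C | intermediate
15 | 8-{[2,4-bis(benzyloxy)-6-oxo-5-(propa-1,2-dien-1-yl)cyclohexa-1,3-dien-1-yl]oxy}-7-methoxy-2H-chromen-2-one (racemic allenyl dienone, formed in the flask in step 9) | COc1ccc2ccc(=O)oc2c1OC1=C(OCc2ccccc2)C=C(OCc2ccccc2)C(C=C=C)C1=O | intermediate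
16 | 8-[2,4-bis(benzyloxy)-6-hydroxy-5-(propa-1,2-dien-1-yl)phenoxy]-7-methoxy-2H-chromen-2-one (formed in the flask in step 9) | COc1ccc2ccc(=O)oc2c1Oc1c(OCc2ccccc2)cc(OCc2ccccc2)c(C=C=C)c1O | intermediate
17 | 8-{[(5Z)-2,4-bis(benzyloxy)-6-oxo-5-(prop-2-en-1-ylidene)cyclohexa-1,3-dien-1-yl]oxy}-7-methoxy-2H-chromen-2-one (ortho-quinone methide, formed in the flask in step 9) | COc1ccc2ccc(=O)oc2c1OC1=C(OCc2ccccc2)C=C(OCc2ccccc2)/C(=C/C=C)C1=O | intermediate
18 | 8-{[5,7-bis(benzyloxy)-2H-chromen-8-yl]oxy}-7-methoxy-2H-chromen-2-one | COc1ccc2ccc(=O)oc2c1Oc1c(OCc2ccccc2)cc(OCc2ccccc2)c2C=CCOc12 | intermediate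
19 | 8-{[5,7-bis(benzyloxy)-2-oxo-2H-chromen-8-yl]oxy}-7-methoxy-2H-chromen-2-one | COc1ccc2ccc(=O)oc2c1Oc1c(OCc2ccccc2)cc(OCc2ccccc2)c2ccc(=O)oc12 | intermediate
20 | 8-[(5,7-dihydroxy-2-oxo-2H-chromen-8-yl)oxy]-7-methoxy-2H-chromen-2-one | COc1ccc2ccc(=O)oc2c1Oc1c(O)cc(O)c2ccc(=O)oc12 | target

**Step count**
Total steps: 11. Longest linear sequence: 11 steps (1 to 20); compounds 6, 8 and 12 enter along the way.

**Steps most likely to fail**

Step 9. At about 210 °C the cascade may be diverted. The dienone from migration to the blocked C8' can be drained by an intramolecular Diels–Alder reaction instead of reverting, the allenylphenol can close to a five-membered furan, and the quinone methide can oligomerize. Fallback: starting from 14, the alkyne is activated by a monovalent gold catalyst, Ph3PAuNTf2 (cat.), in CH2Cl2 at room temperature. A 6-endo-dig intramolecular hydroarylation by C4a', the only free ortho carbon, should give chromene 18 directly with no pericyclic intermediates, and the route continues at 18. No new compound arises on this path (F0).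

Step 6. Each formyl group has only one donor ortho to it, so hydride migration in the Criegee intermediate (giving benzoic acids) may compete with aryl migration, and the oxidation may stall after the first formyl group. Fallback: starting from 7, the formyl groups are replaced by acetyl groups, for which only aryl migration is productive. Addition of MeMgBr in THF at −78 °C should give 1,1'-[5-(benzyloxy)-2-fluoro-1,3-phenylene]di(ethan-1-ol) F1 as a mixture of diastereomers. Oxidation with MnO2 in CH2Cl2 should give 1,1'-[5-(benzyloxy)-2-fluoro-1,3-phenylene]di(ethan-1-one) F2. SNAr with 8 (K2CO3, DMF) should give 8-[2,6-diacetyl-4-(benzyloxy)phenoxy]-7-methoxy-2H-chromen-2-one F3. Baeyer–Villiger oxidation with mCPBA and trifluoroacetic acid in CH2Cl2 should give 5-(benzyloxy)-2-[(7-methoxy-2-oxo-2H-chromen-8-yl)oxy]-1,3-phenylene diacetate F4. Methanolysis with HCl in MeOH returns the route to diol 11.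

Step 10. Oxidation of the methylene may stay incomplete, while the benzylic positions of the benzyl ethers or the electron-rich ring are attacked by the chromium reagent on prolonged heating. Fallback: starting from 18, hydride abstraction with DDQ in CH2Cl2/H2O gives the benzopyrylium ion, which water should trap as the lactol 8-{[5,7-bis(benzyloxy)-2-hydroxy-2H-chromen-8-yl]oxy}-7-methoxy-2H-chromen-2-one F5 (racemic). Oxidation of the lactol with MnO2 in CH2Cl2 should then give 19, where the route continues.

**Further compounds**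
F0 | step 9 | none | none
F1 | step 6 | 1,1'-[5-(benzyloxy)-2-fluoro-1,3-phenylene]di(ethan-1-ol), mixture of diastereomers | CC(O)c1cc(OCc2ccccc2)cc(C(C)O)c1F
F2 | step 6 | 1,1'-[5-(benzyloxy)-2-fluoro-1,3-phenylene]di(ethan-1-one) | CC(=O)c1cc(OCc2ccccc2)cc(C(C)=O)c1F
F3 | step 6 | 8-[2,6-diacetyl-4-(benzyloxy)phenoxy]-7-methoxy-2H-chromen-2-one | COc1ccc2ccc(=O)oc2c1Oc1c(C(C)=O)cc(OCc2ccccc2)cc1C(C)=O
F4 | step 6 | 5-(benzyloxy)-2-[(7-methoxy-2-oxo-2H-chromen-8-yl)oxy]-1,3-phenylene diacetate | COc1ccc2ccc(=O)oc2c1Oc1c(OC(C)=O)cc(OCc2ccccc2)cc1OC(C)=O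
F5 | step 10 | 8-{[5,7-bis(benzyloxy)-2-hydroxy-2H-chromen-8-yl]oxy}-7-methoxy-2H-chromen-2-one, racemic | COc1ccc2ccc(=O)oc2c1Oc1c(OCc2ccccc2)cc(OCc2ccccc2)c2C=CC(O)Oc12
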